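Count hours with one number, the rate at which a flask makes target while its catalyst stays bound.

| setting | elm | ash | maple | grey | teal |
|---|---|---|---|---|---|
| starting material | 0.29 M | 0.47 M | 0.71 M | 0.25 M | 0.80 M |
| protic impurity | 0.24 M | 0.24 M | 0.24 M | 0.240 M | 0.240 M |
| free catalyst | 80 mM | 80 mM | 80 mM | 80 mM | 80 mM |
| temperature | 20 °C | 40 °C | 20 °C |  |  |
| remark | run made earlier | run made earlier | run made earlier | at 25 °C throughout | at 25 °C until 15 h, from then on at 55 °C |
| time |  |  |  | 50 h | 50 h |

| run | time / h | target / % | starting material / % |
|---|---|---|---|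
| elm | 4.00 | 2 | 67 |
| elm | 8.00 | 11 | 57 |
| elm | 15.0 | 18 | 46 |
| elm | 25.0 | 30 | 29 |
| elm | 48.0 | 58 | 6 |
| ash | 2.00 | 12 | 61 |
| ash | 4.00 | 24 | 41 |
| ash | 8.00 | 47 | 14 |
| ash | 12.0 | 65 | 3 |
| ash | 25.0 | 78 | 0 |
| maple | 10.0 | 6 | 76 |
| maple | 20.0 | 12 | 64 |
| maple | 30.0 | 15 | 53 |
| maple | 40.0 | 25 | 44 |
| maple | 48.0 | 25 | 38 |

(scatter of a reading: 1.5 percentage points)

- the numbers in the tables scatter with a standard deviation of 1.5 percentage points

1. which one finishes higher in amount of target, in percent of the starting material charged ("neither" within 2 percentage points) (grey / teal / neither)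
2. amount of target at the end, in percent of the starting material charged, grey
3. amount of target at the end, in percent of the starting material charged, teal

Late in the runs at 20 °C, elm gained 0.00341 M h⁻¹ of target and maple 0.00355 M h⁻¹, about the same despite their different charges. Ash gave 0.0249 M h⁻¹ at 40 °C, a factor of 7.02. 25 °C lies a fraction 0.250 of the way from maple's 20 °C to ash's 40 °C, so I raised that factor to this power, multiplied maple's rate by the outcome and put at 25 °C the value 0.00578 M h⁻¹: the plateau rate, target made per hour with the catalyst held bound.

I then took two extremes. In the first, an idealisation, the protic impurity stayed idle and the plateau rate was supposed to hold to the last of the charge: reckoned so, grey's charge took 43.3 h, less than the 50 h allowed, and teal's, with the power 1.50 for the step up and so 0.107 M h⁻¹ when hot, took 6.64 h after the change. If the impurity instantly took one starting material each, grey kept 4.00% and teal 70.0%.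

Maple shows where the real flasks lie. By its last reading, counting its catalyst as bound, it had lost 0.183 M while holding 0.177 M of target. I assumed the loss scaled with [starting material], so grey should end near 73.4%, and teal, charged above maple, just over its lower extreme.

The forecast also chose grey, with 85% for grey and 65% for teal, below my lower extreme, holding that “selectivity depends mainly on concentration”.

The flasks gave grey: 81.0% in grey and 74.4% in teal.

    starting material + free catalyst → catalyst intermediate A (k = 7.90 M⁻¹ h⁻¹, Ea = 56.0 kJ mol⁻¹)
    catalyst intermediate A ⇌ catalyst intermediate B (K = 0.110, k = 0.440 h⁻¹, Ea = 102 kJ mol⁻¹, ΔH = −16.0 kJ mol⁻¹)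
    catalyst intermediate B → free catalyst + target (k = 1.10 h⁻¹, Ea = 88.0 kJ mol⁻¹)
    starting material + protic impurity → quenched substrate (k = 0.0870 M⁻¹ h⁻¹, Ea = 72.0 kJ mol⁻¹)
    (constants at 25 °C)

In grey at 5.51 h, free catalyst had a half-life of 0.69 h by binding starting material, shorter than the 1.6 h of the forward step of catalyst intermediate A. At 25.0 h that intermediate, the resting state, held 61.7% of grey's catalyst. The plateau rate gives 57.8% of target by then, and grey held 58.1%. Scaled by the power −0.750 of the same factor to a flask like grey kept at 10 °C, it gives 26.8% at 50.0 h, and that flask held 21.9%.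

The numbers in the tables were generated by integration from invented constants; noise was put on by code.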